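**Plan**

- Retrosynthesis: after removal of the isopropylidene and benzyl groups, the two aryl–carbon bonds (Ar–C2 and Ar–C6) of the 3,7-dioxabicyclo[3.3.0]octane are cut. This leaves two equivalents of an arylzinc and a twofold-symmetric bis-lactol diacetate, which goes back through the bis-γ-lactone (acyl bonds C2–O3 and C6–O7) to a 2,3-bis(benzyloxymethyl)tartrate acetonide (bonds C1–C8 and C5–C4) and D-tartrate.
- Enabling feature: C2 and C6 are acetal-level carbons of ring A (C1–C2–O3–C4–C5) and ring B (C5–C6–O7–C8–C1), each next to a quaternary carbinol carbon (C1, C5). Without its aryl groups the core is a tartaric acid whose carboxyl carbons are C2/C6 and whose α-hydrogens are replaced by the C8/C4 methylenes.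
- Forward: two enolate alkylations attach C8 and C4, hydrogenolysis closes rings A and B as lactones onto the dioxolane, reductive acetylation gives the bis-lactol diacetate, both aryl groups are added in one operation, and two deprotections finish.
- Stereochemistry: C1 and C5 come from (S,S)-tartrate by alkylation with retention; C2 and C6 are set in the arylation by the neighbouring tertiary C–O bonds (aryl cis to oxygen, exo).

Key step: step 6

Assumption: the lithium enolate of the tartrate acetonide takes up alkyl and alkoxymethyl halides with retention (new group cis to the ester on the neighbouring carbon), the known course for this enolate; the (S,S) series is chosen on that basis.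

**Step 1**
Reactants: 1 dimethyl (4S,5S)-2,2-dimethyl-1,3-dioxolane-4,5-dicarboxylate (commercial acetonide of dimethyl D-tartrate); 2 benzyl chloromethyl ether
Product: 4 dimethyl (4S,5S)-4-[(benzyloxy)methyl]-2,2-dimethyl-1,3-dioxolane-4,5-dicarboxylate, via lithium enolate 3 (not isolated)
Conditions: LiN(iPr)2 (1.1 equiv), THF/DMPU, −78 °C; then 2 (1.2 equiv), −78 °C
Reagents that add atoms: benzyl chloromethyl ether (compound 2), ClCOCc1ccccc1
Why: Ester enolate C-alkylation of a tartrate acetonide: the enolate is stable at −78 °C because its β-oxygen is held in the ring, and it should take up the alkoxymethyl chloride cis to the ester on the neighbouring carbon, so the quaternary centre forms with retention (esters stay trans); the minor cis-diester epimer, which would lead into the enantiomeric series, is removed by chromatography here.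

**Step 2**
Reactants: 4 dimethyl (4S,5S)-4-[(benzyloxy)methyl]-2,2-dimethyl-1,3-dioxolane-4,5-dicarboxylate; 2 benzyl chloromethyl ether
Product: 6 dimethyl (4S,5S)-4,5-bis[(benzyloxy)methyl]-2,2-dimethyl-1,3-dioxolane-4,5-dicarboxylate, via lithium enolate 5 (not isolated)
Conditions: LiN(iPr)2 (1.3 equiv), THF/DMPU, −78 °C; then 2 (1.5 equiv), −78 → −40 °C
Reagents that add atoms: benzyl chloromethyl ether (compound 2), ClCOCc1ccccc1
Why: A second ester enolate C-alkylation of the same kind: the only remaining α-hydrogen is removed and the electrophile should again enter on the face of the neighbouring ester, away from the bulkier benzyloxymethyl arm, giving the twofold-symmetric trans-diester in which each CH2OBn is cis to the ester on the other ring carbon.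

**Step 3**
Reactants: 6 dimethyl (4S,5S)-4,5-bis[(benzyloxy)methyl]-2,2-dimethyl-1,3-dioxolane-4,5-dicarboxylate
Product: 8 (1S,5S)-1,5-(isopropylidenedioxy)-3,7-dioxabicyclo[3.3.0]octane-2,6-dione, via diol diester 7 (not isolated)
Conditions: H2 (1 atm), Pd/C (10%), EtOAc, rt; then PPTS (cat.), PhMe, 5 Å MS, 80 °C
Reagents that add atoms: none
Why: Benzyl ether hydrogenolysis followed by acid-catalysed γ-lactonisation (intramolecular transesterification): each freed CH2OH is cis to the ester on the neighbouring carbon, so two five-membered lactones should close onto the dioxolane C4–C5 bond (C1–C5 of the bicycle) without touching a stereocentre, and any cis-diester isomer carried from step 2 cannot close and is separated.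

**Step 4**
Reactants: 8 (1S,5S)-1,5-(isopropylidenedioxy)-3,7-dioxabicyclo[3.3.0]octane-2,6-dione
Product: 10 (1S,5S)-2,6-diacetoxy-1,5-(isopropylidenedioxy)-3,7-dioxabicyclo[3.3.0]octane (anomer mixture), via bis(diisobutylaluminium) lactolate 9 (not isolated)
Conditions: iBu2AlH (2.3 equiv), CH2Cl2, −78 °C; then pyridine, DMAP, Ac2O, −78 → 0 °C
Reagents that add atoms: acetic anhydride, CC(=O)OC(C)=O
Why: Reductive acetylation of a lactone: iBu2AlH stops at the tetrahedral aluminium lactolate at −78 °C, which is acetylated in the flask before it can open to the hydroxy aldehyde; the acetal carbons C2 and C6 form as anomer mixtures, which is immaterial because both are ionised in step 6.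

**Step 5**
Reactants: 11 4-benzyloxy-3-methoxybromobenzene
Product: 13 (4-benzyloxy-3-methoxyphenyl)zinc bromide (used as a solution), via aryllithium 12 (not isolated)
Conditions: n-BuLi (1.05 equiv), THF, −78 °C; then ZnBr2 (1.1 equiv), −78 °C → rt; THF exchanged for PhMe/n-Bu2O
Reagents that add atoms: zinc dibromide, Br[Zn]Br
Why: Bromine–lithium exchange followed by transmetalation from lithium to zinc; the benzyl and methyl ethers are inert and the arylzinc halide is mild enough to be combined with a Lewis acid.

**Step 6**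
Reactants: 10 (1S,5S)-2,6-diacetoxy-1,5-(isopropylidenedioxy)-3,7-dioxabicyclo[3.3.0]octane (anomer mixture); 13 (4-benzyloxy-3-methoxyphenyl)zinc bromide
Product: 15 (1R,2S,5R,6S)-2,6-bis(4-benzyloxy-3-methoxyphenyl)-1,5-(isopropylidenedioxy)-3,7-dioxabicyclo[3.3.0]octane, via mono-aryl monoacetate 14 (not isolated)
Conditions: 13 (5 equiv), BF3·OEt2 (3 equiv), CH2Cl2/PhMe/n-Bu2O, −78 → −20 °C
Reagents that add atoms: (4-benzyloxy-3-methoxyphenyl)zinc bromide (compound 13), COc1cc([Zn]Br)ccc1OCc1ccccc1
Why: BF3·OEt2 removes acetate from C2 of 10 to give a five-membered oxocarbenium ion (C2=O3+), the arylzinc transfers its aryl group from zinc to this carbon, and the same ionisation and aryl transfer at C6 of mono-aryl acetate 14 complete the double C-arylation; both anomers of the diacetate converge on the same cations. The closest known reaction type is the Lewis acid-promoted C-arylation of furanosyl acetates and halides with arylzinc reagents used for C-aryl glycosides. No ring is closed, because rings A and B are already in place. Each new stereocentre (C2, C6) is controlled by the adjacent quaternary carbon (C1, C5): five-membered oxocarbenium ions that carry an alkoxy group on the neighbouring carbon react by inside attack on the envelope with that C–O bond pseudo-equatorial, which places the nucleophile cis to the C–O bond and trans to the carbon branch (C8 at C1, C4 at C5), i.e. exo. The step needs facial selectivity at both centres, and the substrate should secure it through this stereoelectronic preference together with the methylene of the other ring, which flanks the opposite face, while the twofold symmetry makes the two arylations equivalent. The benzyl ethers, the ketal and the first-formed benzylic ether should survive BF3·OEt2 at low temperature.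

**Step 7**
Reactants: 15 (1R,2S,5R,6S)-2,6-bis(4-benzyloxy-3-methoxyphenyl)-1,5-(isopropylidenedioxy)-3,7-dioxabicyclo[3.3.0]octane
Product: 16 (1R,2S,5R,6S)-2,6-bis(4-benzyloxy-3-methoxyphenyl)-3,7-dioxabicyclo[3.3.0]octane-1,5-diol
Conditions: AcOH/H2O (4:1), 50 °C
Reagents that add atoms: none
Why: Acid-catalysed hydrolysis of an isopropylidene ketal; dilute aqueous acetic acid is chosen because the benzylic ring C–O bonds, although attached to electron-rich arenes, are deactivated towards ionisation by the oxygenated quaternary carbon next to them, and no stereocentre is involved.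

**Step 8**
Reactants: 16 (1R,2S,5R,6S)-2,6-bis(4-benzyloxy-3-methoxyphenyl)-3,7-dioxabicyclo[3.3.0]octane-1,5-diol
Product: 17 (1R,2S,5R,6S)-2,6-bis(4-hydroxy-3-methoxyphenyl)-3,7-dioxabicyclo[3.3.0]octane-1,5-diol (target)
Conditions: H2 (1 atm), Pd/C (10%), EtOAc/EtOH, rt, stopped at full debenzylation
Reagents that add atoms: none
Why: Catalytic hydrogenolysis of aryl benzyl ethers, which should be much faster than cleavage of the hindered dialkyl benzylic bonds C2–O3 and C6–O7 in a neutral solvent.

**Compound list**

1 | dimethyl (4S,5S)-2,2-dimethyl-1,3-dioxolane-4,5-dicarboxylate (dimethyl 2,3-O-isopropylidene-D-tartrate) | COC(=O)[C@H]1OC(C)(C)O[C@@H]1C(=O)OC | starting material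
2 | benzyl chloromethyl ether | ClCOCc1ccccc1 | starting material
3 | lithium enolate of 1 (remaining centre S) | COC(=O)[C@H]1OC(C)(C)OC1=C(OC)O[Li] | intermediate
4 | dimethyl (4S,5S)-4-[(benzyloxy)methyl]-2,2-dimethyl-1,3-dioxolane-4,5-dicarboxylate | COC(=O)[C@@]1(COCc2ccccc2)OC(C)(C)O[C@@H]1C(=O)OC | intermediate
5 | lithium enolate of 4 (quaternary centre S) | COC(=O)[C@@]1(COCc2ccccc2)OC(C)(C)OC1=C(OC)O[Li] | intermediate
6 | dimethyl (4S,5S)-4,5-bis[(benzyloxy)methyl]-2,2-dimethyl-1,3-dioxolane-4,5-dicarboxylate | COC(=O)[C@@]1(COCc2ccccc2)OC(C)(C)O[C@]1(COCc2ccccc2)C(=O)OC | intermediate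
7 | dimethyl (4S,5S)-4,5-bis(hydroxymethyl)-2,2-dimethyl-1,3-dioxolane-4,5-dicarboxylate | COC(=O)[C@@]1(CO)OC(C)(C)O[C@]1(CO)C(=O)OC | intermediate
8 | (1S,5S)-1,5-(isopropylidenedioxy)-3,7-dioxabicyclo[3.3.0]octane-2,6-dione (acetonide-bridged bis-γ-lactone) | O=C1OC[C@@]2(OC(C)(C)O3)C(=O)OC[C@@]123 | intermediate
9 | bis(diisobutylaluminium) lactolate of 8 (C2/C6 mixture) | CC(C)C[Al](CC(C)C)OC1OC[C@@]2(OC(C)(C)O3)C(O[Al](CC(C)C)CC(C)C)OC[C@@]123 | intermediate
10 | (1S,5S)-2,6-diacetoxy-1,5-(isopropylidenedioxy)-3,7-dioxabicyclo[3.3.0]octane (anomer mixture) | CC(=O)OC1OC[C@@]2(OC(C)(C)O3)C(OC(C)=O)OC[C@@]123 | intermediate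
11 | 4-benzyloxy-3-methoxybromobenzene | COc1cc(Br)ccc1OCc1ccccc1 | starting material
12 | (4-benzyloxy-3-methoxyphenyl)lithium | COc1cc([Li])ccc1OCc1ccccc1 | intermediate
13 | (4-benzyloxy-3-methoxyphenyl)zinc bromide | COc1cc([Zn]Br)ccc1OCc1ccccc1 | intermediate
14 | (1R,2S,5S)-6-acetoxy-2-(4-benzyloxy-3-methoxyphenyl)-1,5-(isopropylidenedioxy)-3,7-dioxabicyclo[3.3.0]octane (C6 anomer mixture) | COc1cc([C@@H]2OC[C@@]3(OC(C)(C)O4)C(OC(C)=O)OC[C@@]234)ccc1OCc1ccccc1 | intermediate
15 | (1R,2S,5R,6S)-2,6-bis(4-benzyloxy-3-methoxyphenyl)-1,5-(isopropylidenedioxy)-3,7-dioxabicyclo[3.3.0]octane | COc1cc([C@@H]2OC[C@@]3(OC(C)(C)O4)[C@H](c5ccc(OCc6ccccc6)c(OC)c5)OC[C@@]234)ccc1OCc1ccccc1 | intermediate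
16 | (1R,2S,5R,6S)-2,6-bis(4-benzyloxy-3-methoxyphenyl)-3,7-dioxabicyclo[3.3.0]octane-1,5-diol | COc1cc([C@@H]2OC[C@@]3(O)[C@H](c4ccc(OCc5ccccc5)c(OC)c4)OC[C@@]23O)ccc1OCc1ccccc1 | intermediate
17 | (1R,2S,5R,6S)-2,6-bis(4-hydroxy-3-methoxyphenyl)-3,7-dioxabicyclo[3.3.0]octane-1,5-diol | COc1cc([C@@H]2OC[C@@]3(O)[C@H](c4ccc(O)c(OC)c4)OC[C@@]23O)ccc1O | target

**Step count**

Total: 8 steps. Longest linear sequence: 7 steps (steps 1–4 and 6–8); step 5 is a one-step side branch.

**Steps most likely to fail**

Step 6. The aryl group may be delivered to the methylene face of the oxocarbenium ions, because in the propellane the isopropylidene methyl groups lie over the oxygen face and could override the stereoelectronic preference; this would give endo-aryl isomers. The fallback reverses the order in which aryl and hydrogen arrive, so that the same facial bias works in the desired sense. It sets out from bis-lactone 8. Aryllithium 12 (made from 11 as in step 5, without the zinc salt) is added at −78 °C in THF and, after aqueous work-up, should give 2,6-bis(4-benzyloxy-3-methoxyphenyl)-2,6-dihydroxy-1,5-(isopropylidenedioxy)-3,7-dioxabicyclo[3.3.0]octane F1. Et3SiH and BF3·OEt2 in CH2Cl2/MeCN at −40 °C then reduce the aryl-stabilised oxocarbenium ions; hydride entering on the methylene face leaves both aryl groups on the oxygen face. The fallback comes back to the route at 15.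

Step 2. The second alkylation may show poor facial selectivity, since the neighbouring carbon now carries two substituents of similar size, or the hindered enolate may form slowly and decompose. The fallback locks the second centre in a ring. It sets out from 4. Hydrogenolysis (H2, Pd/C, EtOAc) gives dimethyl (4S,5S)-4-(hydroxymethyl)-2,2-dimethyl-1,3-dioxolane-4,5-dicarboxylate F2, which should lactonise under PPTS in toluene to methyl (3aS,6aS)-2,2-dimethyl-6-oxotetrahydrofuro[3,4-d][1,3]dioxole-3a(4H)-carboxylate F3. LiN(iPr)2 at −78 °C gives its lithium enolate F4, and benzyl chloromethyl ether 2 then gives methyl (3aS,6aS)-6a-[(benzyloxy)methyl]-2,2-dimethyl-6-oxotetrahydrofuro[3,4-d][1,3]dioxole-3a(4H)-carboxylate F5. Here the new group can only enter cis to the ester on the other ring-fusion carbon, because the two five-membered rings must stay cis-fused. Hydrogenolysis gives the hydroxy lactone ester F6, which closes the second lactone. The fallback comes back to the route at 8.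

Step 7. The acid needed to open the hindered di-tertiary ketal may also ionise the electron-rich benzylic bonds C2–O3 and C6–O7, with epimerisation at C2/C6 or ring opening. The fallback makes the arenes electron-poor before the acid step. It sets out from 15. Hydrogenolysis (H2, Pd/C, EtOAc) gives (1R,2S,5R,6S)-2,6-bis(4-hydroxy-3-methoxyphenyl)-1,5-(isopropylidenedioxy)-3,7-dioxabicyclo[3.3.0]octane F7. Ac2O/pyridine gives the bis(aryl acetate) (1R,2S,5R,6S)-2,6-bis(4-acetoxy-3-methoxyphenyl)-1,5-(isopropylidenedioxy)-3,7-dioxabicyclo[3.3.0]octane F8, whose acetoxy groups disfavour benzylic cations. Aqueous HCl/THF or TFA/H2O then frees (1R,2S,5R,6S)-2,6-bis(4-acetoxy-3-methoxyphenyl)-3,7-dioxabicyclo[3.3.0]octane-1,5-diol F9, and K2CO3 in MeOH at 0 °C removes the aryl acetates. The fallback comes back to the route at 17.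

**Further compounds**

F1 | step 6 | (1S,5S)-2,6-bis(4-benzyloxy-3-methoxyphenyl)-2,6-dihydroxy-1,5-(isopropylidenedioxy)-3,7-dioxabicyclo[3.3.0]octane (C2/C6 mixture) | COc1cc(C2(O)OC[C@@]3(OC(C)(C)O4)C(O)(c5ccc(OCc6ccccc6)c(OC)c5)OC[C@@]234)ccc1OCc1ccccc1
F2 | step 2 | dimethyl (4S,5S)-4-(hydroxymethyl)-2,2-dimethyl-1,3-dioxolane-4,5-dicarboxylate | COC(=O)[C@@]1(CO)OC(C)(C)O[C@@H]1C(=O)OC
F3 | step 2 | methyl (3aS,6aS)-2,2-dimethyl-6-oxotetrahydrofuro[3,4-d][1,3]dioxole-3a(4H)-carboxylate | O=C1OC[C@]2(C(=O)OC)OC(C)(C)O[C@H]12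
F4 | step 2 | lithium enolate of F3 | [Li]OC1OC[C@]2(C(=O)OC)OC(C)(C)OC2=1
F5 | step 2 | methyl (3aS,6aS)-6a-[(benzyloxy)methyl]-2,2-dimethyl-6-oxotetrahydrofuro[3,4-d][1,3]dioxole-3a(4H)-carboxylate | O=C1OC[C@]2(C(=O)OC)OC(C)(C)O[C@]12COCc1ccccc1
F6 | step 2 | methyl (3aS,6aS)-6a-(hydroxymethyl)-2,2-dimethyl-6-oxotetrahydrofuro[3,4-d][1,3]dioxole-3a(4H)-carboxylate | O=C1OC[C@]2(C(=O)OC)OC(C)(C)O[C@]12CO
F7 | step 7 | (1R,2S,5R,6S)-2,6-bis(4-hydroxy-3-methoxyphenyl)-1,5-(isopropylidenedioxy)-3,7-dioxabicyclo[3.3.0]octane | COc1cc([C@@H]2OC[C@@]3(OC(C)(C)O4)[C@H](c5ccc(O)c(OC)c5)OC[C@@]234)ccc1O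
F8 | step 7 | (1R,2S,5R,6S)-2,6-bis(4-acetoxy-3-methoxyphenyl)-1,5-(isopropylidenedioxy)-3,7-dioxabicyclo[3.3.0]octane | COc1cc([C@@H]2OC[C@@]3(OC(C)(C)O4)[C@H](c5ccc(OC(C)=O)c(OC)c5)OC[C@@]234)ccc1OC(C)=O
F9 | step 7 | (1R,2S,5R,6S)-2,6-bis(4-acetoxy-3-methoxyphenyl)-3,7-dioxabicyclo[3.3.0]octane-1,5-diol | COc1cc([C@@H]2OC[C@@]3(O)[C@H](c4ccc(OC(C)=O)c(OC)c4)OC[C@@]23O)ccc1OC(C)=O
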